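**Retrosynthetic overview**
1. Target 38 ⇐ late C2–C3 bond (alkenylchromium addition, then oxidation) and the α-methylene group by Mannich/elimination on a cis-fused lactone; C5 isobutyrate already in place, C1/C2 as acetonide, C9 as OTBS.
2. Lactone ring B ⇐ Ueno–Stork 5-exo radical cyclisation from C6–O onto C7=C8 of a cycloheptene; carbocycle ring A ⇐ ring-closing metathesis of a C7-vinyl/C8-styryl diene.
3. Diene ⇐ key intermolecular carbonyl allylation: reagent-controlled (Z)-γ-alkoxyallylboration of a C5 aldehyde (forms C5–C6, sets C5 and C6).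
4. Aldehyde ⇐ butyrolactone template: C1 quaternary centre by enolate hydroxylation then formaldehyde aldol (both anti to C10-Me); template ⇐ asymmetric (Z)-crotylboration of cinnamaldehyde (forms C9–C10, sets C9 and C10).
5. Ring order: temporary γ-lactone template (made, used, opened) → seven-membered ring A → cis-fused γ-lactone ring B.

Convention (one line): locants are those of the target skeleton – C1 C(OH)(acyl), C2–C4/C15 crotonoyl, C5 CH–O-isobutyryl, C6 CH–O(lactone), C7 ring-fusion CH, C8 CH2, C9 CHOH, C10 CHMe, C11–C13 α-methylene lactone; α/β = below/above ring A drawn C1→C5→C6→C7→C8→C9→C10 clockwise; target = 1α-OH, 2β, 5β-O, 6α-O, 7α-C11, 9β-OH, 10α-Me (1S,5S,6R,7S,9R,10S).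

**Step 1**
Reactants: 1 (E)-cinnamaldehyde; 2 cis-but-2-ene
Product: 4 (3R,4R,1E)-4-methyl-1-phenylhexa-1,5-dien-3-ol, via (Z)-crotyldiisopinocampheylborane 3 (not isolated)
Conditions: 2, KOt-Bu, n-BuLi, THF, –78 → –45 °C; (–)-Ipc2BOMe, –78 °C; BF3·OEt2; 1, –78 °C; then NaOH, H2O2, rt
Reagents that add atoms: none
Why: Brown asymmetric (Z)-crotylboration (intermolecular carbonyl allylation) through a chair Zimmerman–Traxler transition state gives the syn C9-OH/C10-Me pair, with the (–)-Ipc2B group fixing the absolute sense.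

**Step 2**
Reactants: 4 (3R,4R,1E)-4-methyl-1-phenylhexa-1,5-dien-3-ol
Product: 5 (3R,4S,5E)-3-methyl-6-phenylhex-5-ene-1,4-diol
Conditions: 9-BBN (2.2 equiv), THF, 0 °C → rt; NaOH, H2O2, 0 °C
Reagents that add atoms: hydrogen peroxide, OO
Why: Anti-Markovnikov hydroboration–oxidation; 9-BBN takes the terminal vinyl group and leaves the 1,2-disubstituted styryl alkene, and no stereocentre is touched.

**Step 3**
Reactants: 5 (3R,4S,5E)-3-methyl-6-phenylhex-5-ene-1,4-diol
Product: 7 (4R,5S)-4-methyl-5-[(E)-styryl]oxolan-2-one, via lactol 6 (not isolated)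
Conditions: TEMPO (0.2 equiv), PhI(OAc)2 (2.5 equiv), CH2Cl2, rt
Reagents that add atoms: none
Why: TEMPO-catalysed oxidative lactonisation (primary alcohol → aldehyde → lactol → lactone) gives the cis-4-methyl-5-styryl butyrolactone used as stereochemical template.

**Step 4**
Reactants: 7 (4R,5S)-4-methyl-5-[(E)-styryl]oxolan-2-one
Product: 8 (3R,4R,5R)-3-hydroxy-4-methyl-5-[(E)-styryl]oxolan-2-one
Conditions: NaN(SiMe3)2, THF, –78 °C; 2-(phenylsulfonyl)-3-phenyloxaziridine, –78 °C; NH4Cl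
Reagents that add atoms: 2-(phenylsulfonyl)-3-phenyloxaziridine, O=S(=O)(c1ccccc1)N1OC1c1ccccc1
Why: Davis enolate hydroxylation; the oxidant approaches the lactone enolate anti to the cis C10-methyl and C9-styryl groups, giving the 3,4-trans hydroxy lactone (C1 configuration provisional).

**Step 5**
Reactants: 8 (3R,4R,5R)-3-hydroxy-4-methyl-5-[(E)-styryl]oxolan-2-one
Product: 9 (3R,4S,5R)-4-methyl-5-[(E)-styryl]-3-(triethylsilyloxy)oxolan-2-one
Conditions: TESCl, imidazole, DMF, 0 °C → rt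
Reagents that add atoms: chlorotriethylsilane, CC[Si](Cl)(CC)CC
Why: O-silylation masks the hydroxyl so that C1 can be enolised a second time.

**Step 6**
Reactants: 9 (3R,4S,5R)-4-methyl-5-[(E)-styryl]-3-(triethylsilyloxy)oxolan-2-one; 10 formaldehyde (gas from cracked paraformaldehyde)
Product: 11 (3R,4S,5R)-3-(hydroxymethyl)-4-methyl-5-[(E)-styryl]-3-(triethylsilyloxy)oxolan-2-one
Conditions: LiN(i-Pr)2, THF, –78 °C; 10, –78 → –40 °C; NH4Cl
Reagents that add atoms: none
Why: Intermolecular aldol (hydroxymethylation) of the α-silyloxy lactone enolate; formaldehyde adds anti to C10-Me/C9-styryl, so C2 ends β and the C1 oxygen α, which is the target's quaternary C1.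

**Step 7**
Reactants: 11 (3R,4S,5R)-3-(hydroxymethyl)-4-methyl-5-[(E)-styryl]-3-(triethylsilyloxy)oxolan-2-one
Product: 13 (5R,8R,9S)-2,2,9-trimethyl-8-[(E)-styryl]-1,3,7-trioxaspiro[4.4]nonan-6-one, via diol 12 (not isolated)
Conditions: Me2C(OMe)2, CSA (0.1 equiv), MeOH (2 equiv), acetone, rt
Reagents that add atoms: 2,2-dimethoxypropane, COC(C)(C)OC
Why: Acid-catalysed desilylation and transketalisation tie C1-OH and C2-OH into a compact acetonide that survives all steps up to the endgame.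

**Step 8**
Reactants: 13 (5R,8R,9S)-2,2,9-trimethyl-8-[(E)-styryl]-1,3,7-trioxaspiro[4.4]nonan-6-one
Product: 14 (4R)-4-[(2S,3R,4E)-3-hydroxy-5-phenylpent-4-en-2-yl]-N-methoxy-N,2,2-trimethyl-1,3-dioxolane-4-carboxamide
Conditions: MeNH(OMe)·HCl, Me3Al, CH2Cl2, 0 → 40 °C
Reagents that add atoms: N,O-dimethylhydroxylamine hydrochloride, CNOC.Cl
Why: Weinreb aminolysis with the aluminium amide opens the template lactone, freeing C9-OH and giving an amide that can be reduced to the aldehyde without over-reduction.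

**Step 9**
Reactants: 14 (4R)-4-[(2S,3R,4E)-3-hydroxy-5-phenylpent-4-en-2-yl]-N-methoxy-N,2,2-trimethyl-1,3-dioxolane-4-carboxamide
Product: 15 (4R)-4-[(2S,3R,4E)-3-(tert-butyldimethylsilyloxy)-5-phenylpent-4-en-2-yl]-N-methoxy-N,2,2-trimethyl-1,3-dioxolane-4-carboxamide
Conditions: TBSOTf, 2,6-lutidine, CH2Cl2, –78 → 0 °C
Reagents that add atoms: tert-butyldimethylsilyl triflate, CC(C)(C)[Si](C)(C)OS(=O)(=O)C(F)(F)F
Why: Silylation of the allylic C9-OH blocks relactonisation and distinguishes C9-O from the hydroxyls made later.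

**Step 10**
Reactants: 15 (4R)-4-[(2S,3R,4E)-3-(tert-butyldimethylsilyloxy)-5-phenylpent-4-en-2-yl]-N-methoxy-N,2,2-trimethyl-1,3-dioxolane-4-carboxamide
Product: 16 (4R)-4-[(2S,3R,4E)-3-(tert-butyldimethylsilyloxy)-5-phenylpent-4-en-2-yl]-2,2-dimethyl-1,3-dioxolane-4-carbaldehyde
Conditions: i-Bu2AlH, THF, –78 °C; aq. potassium sodium tartrate
Reagents that add atoms: none
Why: Weinreb amide reduction stops at the aldehyde through the chelated tetrahedral intermediate, and the quaternary α-carbon cannot epimerise.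

**Step 11**
Reactants: 16 (4R)-4-[(2S,3R,4E)-3-(tert-butyldimethylsilyloxy)-5-phenylpent-4-en-2-yl]-2,2-dimethyl-1,3-dioxolane-4-carbaldehyde; 17 allyl methoxymethyl ether
Product: 19 (1S,2R)-1-{(4R)-4-[(2S,3R,4E)-3-(tert-butyldimethylsilyloxy)-5-phenylpent-4-en-2-yl]-2,2-dimethyl-1,3-dioxolan-4-yl}-2-(methoxymethoxy)but-3-en-1-ol, via (Z)-3-(methoxymethoxy)allyldiisopinocampheylborane 18 (not isolated)
Conditions: 17, s-BuLi, THF, –78 °C; (–)-Ipc2BOMe; BF3·OEt2; 16, –78 °C → rt; then NaOH, H2O2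
Reagents that add atoms: none
Why: Key intermolecular carbonyl allylation (Brown γ-alkoxyallylboration): the (Z)-reagent in a chair transition state gives the syn C5-OH/C6-OMOM pair and the (–)-Ipc2B group selects the aldehyde face by reagent control, overriding the opposing Felkin preference of the substrate.

**Step 12**
Reactants: 19 (the C5 alcohol from step 11); 20 isobutyric anhydride
Product: 21 2-methylpropanoate (C5 O-isobutyrate) of 19
Conditions: DMAP (1 equiv), Et3N, CH2Cl2, 40 °C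
Reagents that add atoms: none
Why: DMAP-catalysed acylation puts on the target's C5 isobutyrate while C5-OH is the only free hydroxyl.

**Step 13**
Reactants: 21 2-methylpropanoate of 19
Product: 22 ring A cycloheptene (C1/C2 spiro-acetonide; 5β-O-isobutyrate; 6α-OMOM; C7=C8; 9β-OTBS; 10α-Me)
Conditions: second-generation Grubbs catalyst RuCl2(=CHPh)(PCy3)(H2IMes) (5 mol %), CH2Cl2 (5 mM), 40 °C
Reagents that add atoms: none
Why: Ring-closing olefin metathesis of the vinyl and styryl termini closes the seven-membered ring as the cis C7=C8 alkene with loss of styrene; no stereocentre changes.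

**Step 14**
Reactants: 22 ring A cycloheptene MOM ether
Product: 23 ring A cycloheptenol (6α-OH; otherwise as 22)
Conditions: TMSOTf, 2,2′-bipyridyl, CH2Cl2, 0 °C; then H2O, rt
Reagents that add atoms: none
Why: Chemoselective MOM-acetal cleavage through a bipyridinium intermediate under non-protic conditions that ketals, silyl ethers and esters tolerate, freeing only the allylic C6-OH.

**Step 15**
Reactants: 23 ring A cycloheptenol; 24 ethyl vinyl ether
Product: 25 C6 O-(2-bromo-1-ethoxyethyl) mixed acetal of 23 (acetal epimers)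
Conditions: NBS, 24, CH2Cl2, –40 → 0 °C
Reagents that add atoms: N-bromosuccinimide, O=C1CCC(=O)N1Br
Why: Bromoalkoxylation of the enol ether (Ueno–Stork bromoacetal formation) tethers a radical precursor to C6–O; the new acetal centre is an inconsequential mixture.

**Step 16**
Reactants: 25 bromoacetal
Product: 26 cis-fused bicyclic ethyl acetal (2-ethoxytetrahydrofuran on C6/C7; H6 and H7 β; acetal epimers)
Conditions: Bu3SnH, AIBN (cat.), PhH, 80 °C
Reagents that add atoms: none
Why: Ueno–Stork 5-exo-trig radical cyclisation; the tether on the α C6 oxygen delivers C11 to the same face of C7, which enforces the cis ring fusion, and the C8 radical is reduced by the stannane.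

**Step 17**
Reactants: 26 cis-fused bicyclic ethyl acetal
Product: 28 cis-fused γ-lactone (ring B; C11 H2), via lactol 27 (not isolated)
Conditions: CrO3, H2SO4, H2O, acetone, 0 °C
Reagents that add atoms: water, O
Why: Acid hydrolysis of the ethyl acetal and chromic acid oxidation of the lactol give the γ-lactone; acetonide, TBS ether and ester survive the short cold exposure.

**Step 18**
Reactants: 28 cis-fused γ-lactone; 29 N,N-dimethylmethyleneiminium iodide (CH2=NMe2+ I–)
Product: 30 C11 dimethylaminomethyl lactone (Mannich base; exo C11 epimer expected)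
Conditions: LiN(i-Pr)2 (1.05 equiv), THF, –78 °C; 29, –78 → 0 °C
Reagents that add atoms: none
Why: Mannich reaction of the lactone enolate with the iminium salt; the lactone CH2 is deprotonated faster than the hindered isobutyrate CH, and the new C11 centre is destroyed in the next step.

**Step 19**
Reactants: 30 Mannich base
Product: 32 α-methylene lactone (C1/C2 acetonide; 5β-O-isobutyrate; 9β-OTBS), via trimethylammonium iodide 31 (not isolated)
Conditions: MeI, THF, rt; then NaHCO3, CH2Cl2/H2O, rt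
Reagents that add atoms: none
Why: N-quaternisation followed by E1cB β-elimination of trimethylamine gives the exocyclic C11=C13 alkene.

**Step 20**
Reactants: 32 α-methylene lactone acetonide
Product: 33 C1,C2-diol (1α-OH; C2 H2OH)
Conditions: AcOH/H2O 4:1, 40 °C
Reagents that add atoms: none
Why: Acid hydrolysis of the acetonide; the secondary TBS ether, the ester and the α-methylene lactone are stable to aqueous acetic acid.

**Step 21**
Reactants: 33 C1,C2-diol
Product: 34 C2 aldehyde (1α-hydroxy aldehyde)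
Conditions: SO3·pyridine, DMSO, i-Pr2NEt, CH2Cl2, 0 °C
Reagents that add atoms: none
Why: Parikh–Doering oxidation; only the primary C2-OH can be oxidised (C1-OH is tertiary), and it is fast at 0 °C so the isobutyrate does not migrate.

**Step 22**
Reactants: 34 C2 aldehyde; 35 (E)-1-bromoprop-1-ene
Product: 36 C2 allylic alcohol with (E)-propenyl group (C2 epimers)
Conditions: CrCl2 (6 equiv), NiCl2 (2 mol %), DMSO, rt
Reagents that add atoms: none
Why: Nozaki–Hiyama–Kishi coupling; the alkenylchromium species adds only to the aldehyde (ester, lactone and free tertiary OH tolerated) with retention of the (E) geometry, and the C2 carbinol mixture is inconsequential.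

**Step 23**
Reactants: 36 C2 allylic alcohol
Product: 37 9-O-TBS ether of the target (C2 enone)
Conditions: Dess–Martin periodinane, NaHCO3, CH2Cl2, 0 °C → rt
Reagents that add atoms: none
Why: Periodinane oxidation of the secondary allylic alcohol gives the (E)-enone; the tertiary C1-OH is inert and the C2 stereocentre disappears.

**Step 24**
Reactants: 37 9-O-TBS ether of the target
Product: 38 target, (3aS,5R,6S,7S,8S,8aR)-7-[(2E)-but-2-enoyl]-5,7-dihydroxy-6-methyl-3-methylidene-2-oxooctahydro-2H-cyclohepta[b]furan-8-yl 2-methylpropanoate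
Conditions: HF·pyridine, pyridine, THF, 0 °C → rt
Reagents that add atoms: none
Why: Fluoride-mediated desilylation under buffered acidic conditions that leave the ester, the enone and the α-methylene lactone intact.

**Compound list**
1 | (E)-cinnamaldehyde | O=C/C=C/c1ccccc1 | starting material
2 | cis-but-2-ene | C/C=C\C | starting material
3 | (Z)-crotyldiisopinocampheylborane, from (–)-Ipc2BOMe | C[C@H]1[C@H](B(C/C=C\C)[C@@H]3C[C@@H]4C[C@H]([C@H]3C)C4(C)C)C[C@@H]2C[C@H]1C2(C)C | intermediate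
4 | (3R,4R,1E)-4-methyl-1-phenylhexa-1,5-dien-3-ol | c1ccccc1/C=C/[C@@H](O)[C@H](C)C=C | intermediate
5 | (3R,4S,5E)-3-methyl-6-phenylhex-5-ene-1,4-diol | c1ccccc1/C=C/[C@@H](O)[C@H](C)CCO | intermediate
6 | (4R,5S)-4-methyl-5-[(E)-styryl]oxolan-2-ol (lactol, anomers) | C[C@@H]1CC(O)O[C@@H]1/C=C/c1ccccc1 | intermediate
7 | (4R,5S)-4-methyl-5-[(E)-styryl]oxolan-2-one | C[C@@H]1CC(=O)O[C@@H]1/C=C/c1ccccc1 | intermediate
8 | (3R,4R,5R)-3-hydroxy-4-methyl-5-[(E)-styryl]oxolan-2-one | C[C@@H]1[C@@H](O)C(=O)O[C@@H]1/C=C/c1ccccc1 | intermediate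
9 | (3R,4S,5R)-4-methyl-5-[(E)-styryl]-3-(triethylsilyloxy)oxolan-2-one | C[C@@H]1[C@@H](O[Si](CC)(CC)CC)C(=O)O[C@@H]1/C=C/c1ccccc1 | intermediate
10 | formaldehyde | C=O | starting material
11 | (3R,4S,5R)-3-(hydroxymethyl)-4-methyl-5-[(E)-styryl]-3-(triethylsilyloxy)oxolan-2-one | C[C@@H]1[C@@](O[Si](CC)(CC)CC)(CO)C(=O)O[C@@H]1/C=C/c1ccccc1 | intermediate
12 | (3R,4S,5R)-3-hydroxy-3-(hydroxymethyl)-4-methyl-5-[(E)-styryl]oxolan-2-one | C[C@@H]1[C@@](O)(CO)C(=O)O[C@@H]1/C=C/c1ccccc1 | intermediate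
13 | (5R,8R,9S)-2,2,9-trimethyl-8-[(E)-styryl]-1,3,7-trioxaspiro[4.4]nonan-6-one | C[C@@H]1[C@@]2(COC(C)(C)O2)C(=O)O[C@@H]1/C=C/c1ccccc1 | intermediate
14 | (4R)-4-[(2S,3R,4E)-3-hydroxy-5-phenylpent-4-en-2-yl]-N-methoxy-N,2,2-trimethyl-1,3-dioxolane-4-carboxamide | c1ccccc1/C=C/[C@@H](O)[C@H](C)[C@@]1(COC(C)(C)O1)C(=O)N(C)OC | intermediate
15 | (4R)-4-[(2S,3R,4E)-3-(tert-butyldimethylsilyloxy)-5-phenylpent-4-en-2-yl]-N-methoxy-N,2,2-trimethyl-1,3-dioxolane-4-carboxamide | c1ccccc1/C=C/[C@@H](O[Si](C)(C)C(C)(C)C)[C@H](C)[C@@]1(COC(C)(C)O1)C(=O)N(C)OC | intermediate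
16 | (4R)-4-[(2S,3R,4E)-3-(tert-butyldimethylsilyloxy)-5-phenylpent-4-en-2-yl]-2,2-dimethyl-1,3-dioxolane-4-carbaldehyde | c1ccccc1/C=C/[C@@H](O[Si](C)(C)C(C)(C)C)[C@H](C)[C@@]1(COC(C)(C)O1)C=O | intermediate
17 | allyl methoxymethyl ether, 3-(methoxymethoxy)prop-1-ene | C=CCOCOC | starting material
18 | (Z)-3-(methoxymethoxy)allyldiisopinocampheylborane, from (–)-Ipc2BOMe | C[C@H]1[C@H](B(C/C=C\OCOC)[C@@H]3C[C@@H]4C[C@H]([C@H]3C)C4(C)C)C[C@@H]2C[C@H]1C2(C)C | intermediate
19 | (1S,2R)-1-{(4R)-4-[(2S,3R,4E)-3-(tert-butyldimethylsilyloxy)-5-phenylpent-4-en-2-yl]-2,2-dimethyl-1,3-dioxolan-4-yl}-2-(methoxymethoxy)but-3-en-1-ol | c1ccccc1/C=C/[C@@H](O[Si](C)(C)C(C)(C)C)[C@H](C)[C@@]1(COC(C)(C)O1)[C@H]([C@H](OCOC)C=C)O | intermediate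
20 | isobutyric anhydride | CC(C)C(=O)OC(=O)C(C)C | starting material
21 | 2-methylpropanoate (C5 ester) of 19 | c1ccccc1/C=C/[C@@H](O[Si](C)(C)C(C)(C)C)[C@H](C)[C@@]1(COC(C)(C)O1)[C@H]([C@H](OCOC)C=C)OC(=O)C(C)C | intermediate
22 | ring A cyclohept-7-ene: C1/C2 spiro-acetonide (C1–O α), 5β-O-isobutyrate, 6α-OMOM, 9β-OTBS, 10α-Me | C1=C[C@@H](OCOC)[C@H](OC(=O)C(C)C)[C@]2(COC(C)(C)O2)[C@@H](C)[C@@H]1O[Si](C)(C)C(C)(C)C | intermediate
23 | 6α-alcohol of 22 (MOM removed) | C1=C[C@@H](O)[C@H](OC(=O)C(C)C)[C@]2(COC(C)(C)O2)[C@@H](C)[C@@H]1O[Si](C)(C)C(C)(C)C | intermediate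
24 | ethyl vinyl ether | C=COCC | starting material
25 | C6 O-(2-bromo-1-ethoxyethyl) mixed acetal of 23 (acetal epimers) | C1=C[C@@H](OC(CBr)OCC)[C@H](OC(=O)C(C)C)[C@]2(COC(C)(C)O2)[C@@H](C)[C@@H]1O[Si](C)(C)C(C)(C)C | intermediate
26 | cis-fused bicyclic ethyl acetal (C12 acetal epimers; H6, H7 β; C1/C2 acetonide, 5β-O-isobutyrate, 9β-OTBS, 10α-Me) | C1C(OCC)O[C@@H]2[C@H]1C[C@@H](O[Si](C)(C)C(C)(C)C)[C@H](C)[C@@]3(COC(C)(C)O3)[C@H]2OC(=O)C(C)C | intermediate
27 | lactol corresponding to 26 | C1C(O)O[C@@H]2[C@H]1C[C@@H](O[Si](C)(C)C(C)(C)C)[C@H](C)[C@@]3(COC(C)(C)O3)[C@H]2OC(=O)C(C)C | intermediate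
28 | cis-fused γ-lactone (C11 H2; other groups as 26) | C1C(=O)O[C@@H]2[C@H]1C[C@@H](O[Si](C)(C)C(C)(C)C)[C@H](C)[C@@]3(COC(C)(C)O3)[C@H]2OC(=O)C(C)C | intermediate
29 | N,N-dimethylmethyleneiminium iodide | C[N+](C)=C.[I-] | starting material
30 | C11 dimethylaminomethyl lactone (exo epimer drawn) | CN(C)C[C@@H]1C(=O)O[C@@H]2[C@H]1C[C@@H](O[Si](C)(C)C(C)(C)C)[C@H](C)[C@@]3(COC(C)(C)O3)[C@H]2OC(=O)C(C)C | intermediate
31 | C11 trimethylammoniomethyl lactone iodide | C[N+](C)(C)C[C@@H]1C(=O)O[C@@H]2[C@H]1C[C@@H](O[Si](C)(C)C(C)(C)C)[C@H](C)[C@@]3(COC(C)(C)O3)[C@H]2OC(=O)C(C)C.[I-] | intermediate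
32 | α-methylene lactone with C1/C2 acetonide, 5β-O-isobutyrate, 9β-OTBS | C=C1C(=O)O[C@@H]2[C@H]1C[C@@H](O[Si](C)(C)C(C)(C)C)[C@H](C)[C@@]3(COC(C)(C)O3)[C@H]2OC(=O)C(C)C | intermediate
33 | C1,C2-diol (1α-OH, C2 H2OH) of 32 | C=C1C(=O)O[C@@H]2[C@H]1C[C@@H](O[Si](C)(C)C(C)(C)C)[C@H](C)[C@@](O)(CO)[C@H]2OC(=O)C(C)C | intermediate
34 | C2 aldehyde (1α-hydroxy aldehyde) | C=C1C(=O)O[C@@H]2[C@H]1C[C@@H](O[Si](C)(C)C(C)(C)C)[C@H](C)[C@@](O)(C=O)[C@H]2OC(=O)C(C)C | intermediate
35 | (E)-1-bromoprop-1-ene | C/C=C/Br | starting material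
36 | C2 allylic alcohol, (E)-1-hydroxybut-2-enyl side chain (C2 epimers) | C=C1C(=O)O[C@@H]2[C@H]1C[C@@H](O[Si](C)(C)C(C)(C)C)[C@H](C)[C@@](O)(C(O)/C=C/C)[C@H]2OC(=O)C(C)C | intermediate
37 | 9-O-TBS ether of the target | C=C1C(=O)O[C@@H]2[C@H]1C[C@@H](O[Si](C)(C)C(C)(C)C)[C@H](C)[C@@](O)(C(=O)/C=C/C)[C@H]2OC(=O)C(C)C | intermediate
38 | (3aS,5R,6S,7S,8S,8aR)-7-[(2E)-but-2-enoyl]-5,7-dihydroxy-6-methyl-3-methylidene-2-oxooctahydro-2H-cyclohepta[b]furan-8-yl 2-methylpropanoate | C=C1C(=O)O[C@@H]2[C@H]1C[C@@H](O)[C@H](C)[C@@](O)(C(=O)/C=C/C)[C@H]2OC(=O)C(C)C | target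

**Totals and risks**
Total step count: 24. Longest linear sequence: 24 steps (from 1).

Most likely to fail, step 8 (aminolysis of the hindered lactone): the carbonyl of 13 sits next to a quaternary spiro carbon, so ring opening may stall or the hydroxy amide may relactonise. The fallback sets out from 13 and comes back at 19. Reduce 13 with i-Bu2AlH (CH2Cl2, –78 °C) to the lactol (5R,8R,9S)-2,2,9-trimethyl-8-[(E)-styryl]-1,3,7-trioxaspiro[4.4]nonan-6-ol F1. Treat this lactol, through its open hydroxy-aldehyde form, with excess borane 18 (THF, –78 °C → rt; NaOH, H2O2) to obtain the C9,C5-diol F2. Then silylate only the unhindered allylic C9-OH (TBSCl, imidazole, DMF, 0 °C), which gives 19 and skips 14–16.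

Most likely to fail, step 11 (key allylboration): the aldehyde is neopentyl-like and the reagent has to override the substrate's Felkin preference. The fallback sets out from 16 (with 17) and comes back at 19. Lithiate 17 (s-BuLi, THF, –78 °C) and quench with Bu3SnCl to obtain tributyl[(Z)-3-(methoxymethoxy)allyl]stannane F3. Add it to 16 pre-complexed with MgBr2·OEt2 (CH2Cl2, –20 °C). Control then passes from the reagent to the substrate: α-chelation between the aldehyde and the C1 ketal oxygen exposes the face next to the tied-back C2 methylene, which is the face required, and the open transition state again gives the syn C5/C6 pair.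

Most likely to fail, step 18 (Mannich methylenation beside the C5 ester): the lactone enolate may attack or be accompanied by enolisation of the isobutyrate. The fallback sets out from 23 and comes back at 32, avoiding any enolate. Bromoalkoxylate methoxyallene with NBS and alcohol 23 (CH2Cl2, –40 °C) to give the C6 O-(2-bromo-1-methoxyallyl) mixed acetal F4. Cyclise it by 5-exo vinyl-radical closure (Bu3SnH, AIBN, PhH, 80 °C) to the cis-fused 3-methylene-2-methoxytetrahydrofuran F5. Oxidise this acetal with CrO3/H2SO4 in acetone (0 °C) to the α-methylene lactone 32.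

**Further compounds**
F1 | step 8 | (5R,8R,9S)-2,2,9-trimethyl-8-[(E)-styryl]-1,3,7-trioxaspiro[4.4]nonan-6-ol (lactol, anomers) | C[C@@H]1[C@@]2(COC(C)(C)O2)C(O)O[C@@H]1/C=C/c1ccccc1
F2 | step 8 | (1S,2R)-1-{(4R)-4-[(2S,3R,4E)-3-hydroxy-5-phenylpent-4-en-2-yl]-2,2-dimethyl-1,3-dioxolan-4-yl}-2-(methoxymethoxy)but-3-en-1-ol | c1ccccc1/C=C/[C@@H](O)[C@H](C)[C@@]1(COC(C)(C)O1)[C@H]([C@H](OCOC)C=C)O
F3 | step 11 | tributyl[(Z)-3-(methoxymethoxy)allyl]stannane | CCCC[Sn](CCCC)(CCCC)C/C=C\OCOC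
F4 | step 18 | C6 O-(2-bromo-1-methoxyallyl) mixed acetal of 23 (acetal epimers) | C1=C[C@@H](OC(OC)C(Br)=C)[C@H](OC(=O)C(C)C)[C@]2(COC(C)(C)O2)[C@@H](C)[C@@H]1O[Si](C)(C)C(C)(C)C
F5 | step 18 | cis-fused 2-methoxy-3-methylenetetrahydrofuran acetal (acetal epimers; other groups as 26) | C=C1C(OC)O[C@@H]2[C@H]1C[C@@H](O[Si](C)(C)C(C)(C)C)[C@H](C)[C@@]3(COC(C)(C)O3)[C@H]2OC(=O)C(C)C
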